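**Retrosynthetic overview**

Numbering: ring A is the 4-hydroxy-3-methoxyphenyl ring on C7, ring B is the 2,6-dimethoxyphenoxy ring bound through O4', and C7–C8–C9 is the propane chain; the target is the threo (7R,8R) 8-O-4' neolignan.
Last disconnection: the C9 alcohol, the cinnamyl alcohol on ring B and the ring A phenol are traced back to an ethyl ester, a methyl cinnamate and an aryl acetate, all released by one hydride reduction.
Key disconnection: C8 is the one atom bonded to all three building blocks (O4' of ring B, the benzylic carbinol C7 on ring A, and C9). It is therefore treated as a carbene carbon, electrophilic towards O4' and then, as the oxonium ylide, nucleophilic towards the ring A aldehyde carbon; C8–O4', C7–C8 and both stereocentres come from ethyl diazoacetate, methyl sinapate and vanillin acetate in one operation.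
Methyl sinapate comes from sinapic acid by esterification; no ring is formed in the route, as both benzene rings are bought.

Key step: step 2

Assumption: the sense of induction of the phosphoric acid cannot be derived with confidence for this untested substrate combination; the (R)-acid is written, and its mirror image would be used if a first run shows that it leads to the (7S,8S) series.

**Route**

Step 1
Reactants: 1 (E)-sinapic acid
Product: 2 methyl (E)-sinapate
Conditions: MeOH, cat. H2SO4, reflux
Reagents that add atoms: methanol, CO
Why: Fischer esterification, in which the large excess of methanol drives the acid-catalysed acyl substitution to the methyl ester while the hindered, hydrogen-bonded phenol and the E alkene stay untouched; no stereocentre is formed.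

Step 2
Reactants: 2 methyl (E)-sinapate; 3 ethyl diazoacetate; 4 vanillin acetate (4-formyl-2-methoxyphenyl acetate)
Product: 6 ethyl (2S,3R)-3-(4-acetoxy-3-methoxyphenyl)-3-hydroxy-2-{2,6-dimethoxy-4-[(E)-3-methoxy-3-oxoprop-1-enyl]phenoxy}propanoate (threo; C3 is C7 and C2 is C8), via protic oxonium ylide 5 (not isolated)
Conditions: Rh2(OAc)4 (2 mol %), (R)-3,3'-bis(2,4,6-triisopropylphenyl)-1,1'-binaphthyl-2,2'-diyl hydrogen phosphate (10 mol %), 4 Å MS, CH2Cl2, 0 °C; 2 (1.0 equiv), 4 (2.0 equiv), 3 (1.3 equiv) added over 4 h by syringe pump
Reagents that add atoms: none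
Why: Proposed new method: Rh2(OAc)4 decomposes 3 to an electrophilic rhodium carbene that is captured by the phenol oxygen of 2 to give protic oxonium ylide 5, an enol equivalent of the aryloxyacetate, whose carbon adds to acid-bound aldehyde 4 before the 1,2-proton shift can deliver the plain O–H insertion product, so that C8–O4' and C7–C8 form in one flask and no ring closes. The closest known reaction type is the aldol-type trapping of oxonium ylides made from aryl diazoacetates and alcohols by aldehydes under Rh2(OAc)4 with a chiral acid co-catalyst, and the combination of a phenol with an acceptor-only diazoacetate is the untested extension. C7 is controlled by the phosphoric acid, which donates a hydrogen bond to the aldehyde oxygen and accepts one from the O–H of 5, so that a single aldehyde face is exposed inside the pocket of the 3,3'-aryl groups. C8 and the threo relation are controlled by the geometry of 5, in which the internal O–H···O=C hydrogen bond holds the aryloxy oxygen cis to the ester oxygen as in a Z enolate, and a cyclic acid-bridged transition state with the ring A aryl group pseudo-equatorial then gives the syn adduct, which is threo. The step needs trapping to win over proton transfer, favoured by the acetate that makes 4 more electrophilic than free vanillin, by the excess of 4, by acid activation and by slow addition of 3 at low temperature, and it needs attack at O–H in preference to cyclopropanation, which the electron-poor cinnamate alkene of 2 secures.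

Step 3
Reactants: 6 ethyl (2S,3R)-3-(4-acetoxy-3-methoxyphenyl)-3-hydroxy-2-{2,6-dimethoxy-4-[(E)-3-methoxy-3-oxoprop-1-enyl]phenoxy}propanoate
Product: 7 (1R,2R)-1-(4-hydroxy-3-methoxyphenyl)-2-{4-[(E)-3-hydroxyprop-1-enyl]-2,6-dimethoxyphenoxy}propane-1,3-diol (target, threo, 7R,8R)
Conditions: i-Bu2AlH (10 equiv), CH2Cl2/toluene, −78 °C to 0 °C; then aq. KNaC4H4O6
Reagents that add atoms: none
Why: Hydride reduction with i-Bu2AlH takes both esters to primary alcohols (the enoate by 1,2-reduction, which keeps the E alkene) and cleaves the aryl acetate reductively to the phenol in the same operation, while the C9 ester is consumed as a tetrahedral aluminium hemiacetal at low temperature without enolisation, so the configuration set in step 2 at C7 and C8 is carried unchanged into 7.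

**Compound list**

1 | (E)-sinapic acid | COc1cc(/C=C/C(=O)O)cc(OC)c1O | starting material
2 | methyl (E)-sinapate | COC(=O)/C=C/c1cc(OC)c(O)c(OC)c1 | intermediate
3 | ethyl diazoacetate | CCOC(=O)C=[N+]=[N-] | starting material
4 | vanillin acetate (4-formyl-2-methoxyphenyl acetate) | COc1cc(C=O)ccc1OC(C)=O | starting material
5 | protic oxonium ylide from the carbene of 3 and the phenol oxygen of 2, drawn free of rhodium | CCOC(=O)[CH-][OH+]c1c(OC)cc(/C=C/C(=O)OC)cc1OC | intermediate
6 | ethyl (2S,3R)-3-(4-acetoxy-3-methoxyphenyl)-3-hydroxy-2-{2,6-dimethoxy-4-[(E)-3-methoxy-3-oxoprop-1-enyl]phenoxy}propanoate; threo, same spatial arrangement as (7R,8R) in 7, the C8 descriptor being S only because CO2Et outranks C7 | COc1cc([C@@H](O)[C@@H](C(=O)OCC)Oc2c(OC)cc(/C=C/C(=O)OC)cc2OC)ccc1OC(C)=O | intermediate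
7 | (1R,2R)-1-(4-hydroxy-3-methoxyphenyl)-2-{4-[(E)-3-hydroxyprop-1-enyl]-2,6-dimethoxyphenoxy}propane-1,3-diol | COc1cc([C@@H](O)[C@@H](CO)Oc2c(OC)cc(/C=C/CO)cc2OC)ccc1O | target

**Step count**

Total steps: 3. Longest linear sequence: 3 steps (1 to 2 to 6 to 7).

**Steps most likely to fail**

1. Step 2 (proposed new method). Proton transfer within the oxonium ylide, possibly shuttled by the phosphoric acid itself, may outrun C–C bond formation, so that only O–H insertion takes place. The addition may also proceed with poor facial or threo/erythro control. Oxidation at C7 followed by re-reduction is not used as a remedy for an erythro adduct, because the β-keto ester on that path would lose the C8 configuration by enolisation. The fallback uses known chemistry, sets out from 2 and comes back to the route at 7. Phenol 2 is alkylated in a Williamson ether synthesis with commercial (S)-4-benzyl-3-(chloroacetyl)oxazolidin-2-one, O=C(CCl)N1[C@@H](Cc2ccccc2)COC1=O (K2CO3, cat. NaI, acetone), to give the aryloxyacetyl imide F1. Its Z boron enolate (n-Bu2BOTf, i-Pr2NEt, CH2Cl2, −78 °C) adds to aldehyde 4 in an Evans aldol reaction through a closed chair transition state and should give the syn adduct F2. Syn is threo here, and the (S)-auxiliary leads to the same spatial arrangement at C7 and C8 as in 6. NaBH4 in THF/H2O then removes the auxiliary reductively and cleaves the phenol acetate to give the triol ester F3, and i-Bu2AlH under the conditions of step 3 reduces the cinnamate ester to reach 7.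

2. Step 3. The free C7 hydroxyl becomes an aluminium alkoxide during a reduction that needs many equivalents of hydride; retro-aldol fragmentation or epimerisation at C8 may then compete, one of the three acyl groups may be reduced incompletely, and the polar product may be held back on aluminium salts at work-up. The fallback sets out from 6 and comes back at 7. The C7 hydroxyl is masked first (Et3SiOTf, 2,6-lutidine, CH2Cl2, −78 °C to 0 °C) to give the triethylsilyl ether F4, so that no aldolate can form. i-Bu2AlH then reduces both esters and removes the acetate to give the silyl-protected triol F5, and buffered fluoride (n-Bu4NF, AcOH, THF, 0 °C) frees the C7 hydroxyl to give 7.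

3. Step 1. Conversion may stall at equilibrium, and prolonged heating in acid may lead to addition of methanol to the electron-rich styrene unit or to oligomerisation. The fallback sets out from 1 and comes back at 2: the carboxylate alone is formed with KHCO3 in DMF and alkylated irreversibly with MeI at room temperature, the less acidic phenol staying protonated; no new compound arises on this path (F0).

**Further compounds**

F1 | step 2 | (S)-4-benzyl-3-{2-[2,6-dimethoxy-4-((E)-3-methoxy-3-oxoprop-1-enyl)phenoxy]acetyl}oxazolidin-2-one | COC(=O)/C=C/c1cc(OC)c(OCC(=O)N2[C@@H](Cc3ccccc3)COC2=O)c(OC)c1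
F2 | step 2 | (S)-4-benzyl-3-[(2S,3R)-3-(4-acetoxy-3-methoxyphenyl)-3-hydroxy-2-{2,6-dimethoxy-4-[(E)-3-methoxy-3-oxoprop-1-enyl]phenoxy}propanoyl]oxazolidin-2-one | COc1cc([C@@H](O)[C@@H](C(=O)N2[C@@H](Cc3ccccc3)COC2=O)Oc4c(OC)cc(/C=C/C(=O)OC)cc4OC)ccc1OC(C)=O
F3 | step 2 | methyl (E)-3-{4-[(1R,2R)-1,3-dihydroxy-1-(4-hydroxy-3-methoxyphenyl)propan-2-yl]oxy-3,5-dimethoxyphenyl}prop-2-enoate | COc1cc([C@@H](O)[C@@H](CO)Oc2c(OC)cc(/C=C/C(=O)OC)cc2OC)ccc1O
F4 | step 3 | ethyl (2S,3R)-3-(4-acetoxy-3-methoxyphenyl)-2-{2,6-dimethoxy-4-[(E)-3-methoxy-3-oxoprop-1-enyl]phenoxy}-3-(triethylsilyloxy)propanoate | COc1cc([C@@H](O[Si](CC)(CC)CC)[C@@H](C(=O)OCC)Oc2c(OC)cc(/C=C/C(=O)OC)cc2OC)ccc1OC(C)=O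
F5 | step 3 | (2R,3R)-3-(4-hydroxy-3-methoxyphenyl)-2-{4-[(E)-3-hydroxyprop-1-enyl]-2,6-dimethoxyphenoxy}-3-(triethylsilyloxy)propan-1-ol | COc1cc([C@@H](O[Si](CC)(CC)CC)[C@@H](CO)Oc2c(OC)cc(/C=C/CO)cc2OC)ccc1O
F0 | step 1 | none | none
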